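**Retrosynthetic overview**
Central ring numbering: C1/C2 = OBz, C3/C6 = aryl, C4/C5 = OH. Each 4-hydroxyphenyl ring is a 4-arylcyclohex-2-enone less two hydrogens. Its C1'–C2' come from an ArCH2–CHO side chain on C3 or C6, and its C3'–C6', including the C4' oxygen, come from methyl vinyl ketone.
Disconnections: (i) benzoates on and benzyl ethers off at the end; (ii) both phenol rings back to enones; (iii) both enones by a two-directional Stork–Robinson annulation of the C3/C6 bis(acetaldehyde); (iv) the two Ar–CH2 bonds, which become the biaryl axes, by a double Claisen rearrangement that frees only the C1/C2 oxygens.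
Ring order: the central ring arrives with 3,4-bis(benzyloxy)benzaldehyde and is fully oxygenated in steps 1–2. Both outer rings close together in step 7 and are aromatised together in step 8.

Key step: step 7

Remark: the target has no stereocentre, and the outer rings carry no ortho substituents, so there is no stereogenic axis. It is achiral and there is no enantiomer to select; the only stereocentres in the route are transient.

**Step 1**
Reactants: 1 3,4-bis(benzyloxy)benzaldehyde
Product: 3 3,4-bis(benzyloxy)phenol, via aryl formate 2 (not isolated)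
Conditions: mCPBA, CH2Cl2, 0 °C → rt; aq. NaHCO3 wash; then K2CO3 (cat.), MeOH, rt
Reagents that add atoms: mCPBA, O=C(OO)c1cccc(Cl)c1
Why: Baeyer–Villiger (Dakin-type) oxidation, in which the electron-rich dialkoxyaryl group migrates in the Criegee adduct and the aryl formate is then transesterified by methanol under mild base that leaves the benzyl ethers alone.

**Step 2**
Reactants: 3 3,4-bis(benzyloxy)phenol
Product: 5 4,5-bis(benzyloxy)benzene-1,2-diol, via o-quinone 4 (not isolated)
Conditions: IBX (1.1 equiv), DMF, rt; then aq. Na2S2O4, EtOAc, rt (Ar)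
Reagents that add atoms: IBX, O=C1OI(=O)(O)c2ccccc12
Why: IBX ortho-oxygenation of an electron-rich phenol, in which the aryloxy-iodane delivers oxygen intramolecularly to the less hindered ortho carbon (C6) and collapses to the vinylogous-ester-stabilised o-quinone, which dithionite reduces; the alcohol-free solvent avoids exchange of the benzyloxy groups.

**Step 3**
Reactants: 5 4,5-bis(benzyloxy)benzene-1,2-diol; 6 allyl bromide
Product: 7 1,2-bis(allyloxy)-4,5-bis(benzyloxy)benzene
Conditions: allyl bromide (2.5 equiv), K2CO3, DMF, rt → 50 °C (Ar)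
Reagents that add atoms: allyl bromide 6, C=CCBr
Why: Double Williamson etherification of a catechol with a reactive allylic halide under carbonate base, run without air because 5 reoxidises easily.

**Step 4**
Reactants: 7 1,2-bis(allyloxy)-4,5-bis(benzyloxy)benzene
Product: 9 3,6-diallyl-4,5-bis(benzyloxy)benzene-1,2-diol, via mono-Claisen phenol 8 (not isolated)
Conditions: PhNEt2, 195 °C, sealed tube (Ar)
Reagents that add atoms: none
Why: Two successive aromatic Claisen [3,3] rearrangements, where each allyl group has one free ortho carbon (C3 or C6), both para positions carry benzyloxy groups, and the basic solvent suppresses acid-catalysed cyclisation of the o-allylphenols.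

**Step 5**
Reactants: 9 3,6-diallyl-4,5-bis(benzyloxy)benzene-1,2-diol
Product: 10 1,4-diallyl-2,3-bis(benzyloxy)-5,6-bis(methoxymethoxy)benzene
Conditions: NaH, MOMCl, DMF, 0 °C → rt
Reagents that add atoms: chloromethyl methyl ether (MOMCl), COCCl
Why: Standard acetal protection of both phenoxides; MOM tolerates amine, base and Pd(II) and is removed by acid without touching benzyl ethers, so C1/C2–O stays distinct from C4/C5–O, whereas aryl benzoates installed here would not survive the enamine chemistry.

**Step 6**
Reactants: 10 1,4-diallyl-2,3-bis(benzyloxy)-5,6-bis(methoxymethoxy)benzene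
Product: 12 2,2'-[2,3-bis(benzyloxy)-5,6-bis(methoxymethoxy)-1,4-phenylene]diacetaldehyde, via bis(diol) 11 (not isolated)
Conditions: OsO4 (cat.), NaIO4, 2,6-lutidine, dioxane–H2O (3:1), rt
Reagents that add atoms: osmium tetroxide (catalytic oxygen carrier), O=[Os](=O)(=O)=O; sodium periodate (terminal oxidant), [Na+].[O-]I(=O)(=O)=O
Why: Lemieux–Johnson cleavage (catalytic dihydroxylation, then periodate glycol fission), preferred to ozone because the tetraalkoxybenzene core would compete with the terminal alkenes for ozone; lutidine keeps the medium neutral for the MOM groups and the enolisable aldehydes.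

**Step 7**
Reactants: 12 2,2'-[2,3-bis(benzyloxy)-5,6-bis(methoxymethoxy)-1,4-phenylene]diacetaldehyde; 13 methyl vinyl ketone
Product: 16 4,4'-[2,3-bis(benzyloxy)-5,6-bis(methoxymethoxy)-1,4-phenylene]bis(cyclohex-2-en-1-one) as a dl/meso mixture, via bis(enamine) 14 (not isolated), via bis(keto aldehyde) 15 (not isolated)
Conditions: pyrrolidine (2.4 equiv), 4 Å MS, toluene, 0 °C → rt, concentrate; MVK (2.6 equiv), toluene, 0 → 40 °C; then AcOH–NaOAc–H2O (pH ≈ 5), 70 °C
Reagents that add atoms: methyl vinyl ketone 13, CC(=O)C=C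
Why: Both aldehydes condense with pyrrolidine to the bis(β-aminostyrene) 14, whose benzylic carbons add to the terminal carbon of methyl vinyl ketone (Stork enamine Michael addition), and buffered hydrolysis releases the bis(1,5-keto aldehyde) 15. The pyrrolidinium acetate then present turns each methyl ketone into its terminal enamine/enol, which attacks the neighbouring aldehyde and loses water, so the sequence is a two-directional Stork–Robinson annulation, the established route from arylacetaldehydes to 4-arylcyclohex-2-enones. Both rings close in the same way, by a favoured 6-(enolendo)-exo-trig aldol (the enol C=C lies inside the forming ring and the aldehyde C=O outside it), while attack through the internal CH2 of the ketone, or of the aldehyde α-carbon on the ketone, would give four-membered rings. The two new stereocentres (C4 of each enone) have no controlling element and should form as a dl/meso mixture, which is carried on unseparated because step 8 makes both carbons sp2. The step needs one alkylation per benzylic carbon and no aldehyde self-condensation: preforming the enamines removes free aldehyde before the acceptor is added, and the OBn and OMOM groups flanking each side chain disfavour a second addition that would create a quaternary carbon. The para arrangement keeps the two arms from reacting with each other, and MOM and benzyl ethers tolerate the amine and the pH 5 buffer.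

**Step 8**
Reactants: 16 4,4'-[2,3-bis(benzyloxy)-5,6-bis(methoxymethoxy)-1,4-phenylene]bis(cyclohex-2-en-1-one)
Product: 19 2',3'-bis(benzyloxy)-5',6'-bis(methoxymethoxy)-[1,1':4',1''-terphenyl]-4,4''-diol, via bis(silyl dienol ether) 17 (not isolated), via bis(dienone) 18 (not isolated)
Conditions: LiHMDS, TMSCl, THF, −78 °C; then Pd(OAc)2 (2.2 equiv), MeCN–THF, rt
Reagents that add atoms: none
Why: Saegusa–Ito dehydrosilylation, in which kinetic α'-deprotonation and O-silylation give the cross-conjugated silyloxydienes and Pd(II) β-hydride elimination gives 4-aryl-4H-cyclohexa-2,5-dienones, the keto tautomers of the phenols, so both stereocentres disappear under near-neutral conditions that spare MOM, benzyl and the oxidisable central ring, which DDQ would endanger.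

**Step 9**
Reactants: 19 2',3'-bis(benzyloxy)-5',6'-bis(methoxymethoxy)-[1,1':4',1''-terphenyl]-4,4''-diol
Product: 20 2',3',4,4''-tetrakis(benzyloxy)-5',6'-bis(methoxymethoxy)-1,1':4',1''-terphenyl
Conditions: BnBr, K2CO3, DMF, 50 °C
Reagents that add atoms: benzyl bromide, BrCc1ccccc1
Why: Williamson benzylation of the two unhindered outer phenols, which masks them so that only the C1/C2 oxygens are acylated later.

**Step 10**
Reactants: 20 2',3',4,4''-tetrakis(benzyloxy)-5',6'-bis(methoxymethoxy)-1,1':4',1''-terphenyl
Product: 21 4,4'',5',6'-tetrakis(benzyloxy)-[1,1':4',1''-terphenyl]-2',3'-diol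
Conditions: HCl (conc., cat.), MeOH–THF, 50 °C (Ar)
Reagents that add atoms: none
Why: Acid-catalysed acetal exchange with methanol removes both aryl MOM ethers while aryl benzyl ethers are inert; the air-sensitive catechol is taken on directly.

**Step 11**
Reactants: 21 4,4'',5',6'-tetrakis(benzyloxy)-[1,1':4',1''-terphenyl]-2',3'-diol; 22 benzoyl chloride
Product: 23 4,4'',5',6'-tetrakis(benzyloxy)-[1,1':4',1''-terphenyl]-2',3'-diyl dibenzoate
Conditions: BzCl (3 equiv), Et3N, DMAP (cat.), CH2Cl2, 0 °C → rt
Reagents that add atoms: benzoyl chloride 22, O=C(Cl)c1ccccc1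
Why: DMAP-catalysed O-acylation of the only two free hydroxyl groups, where the acylpyridinium intermediate overcomes the hindrance from the neighbouring aryl rings.

**Step 12**
Reactants: 23 4,4'',5',6'-tetrakis(benzyloxy)-[1,1':4',1''-terphenyl]-2',3'-diyl dibenzoate
Product: 24 4,4'',5',6'-tetrahydroxy-[1,1':4',1''-terphenyl]-2',3'-diyl dibenzoate (target)
Conditions: H2 (1 atm), 10% Pd/C, EtOAc–THF, rt; work-up under Ar
Reagents that add atoms: none
Why: Neutral catalytic hydrogenolysis cleaves all four aryl benzyl ethers and leaves aryl benzoates intact, and since the C3/C6 aryl groups separate each benzoate from the liberated hydroxyls, no acyl migration is expected.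

**Compound list**
1 | 3,4-bis(benzyloxy)benzaldehyde | O=Cc1ccc(OCc2ccccc2)c(OCc2ccccc2)c1 | starting material
2 | 3,4-bis(benzyloxy)phenyl formate | O=COc1ccc(OCc2ccccc2)c(OCc2ccccc2)c1 | intermediate
3 | 3,4-bis(benzyloxy)phenol | Oc1ccc(OCc2ccccc2)c(OCc2ccccc2)c1 | intermediate
4 | 4,5-bis(benzyloxy)cyclohexa-3,5-diene-1,2-dione | O=C1C=C(OCc2ccccc2)C(OCc2ccccc2)=CC1=O | intermediate
5 | 4,5-bis(benzyloxy)benzene-1,2-diol | Oc1cc(OCc2ccccc2)c(OCc2ccccc2)cc1O | intermediate
6 | allyl bromide | C=CCBr | starting material
7 | 1,2-bis(allyloxy)-4,5-bis(benzyloxy)benzene | C=CCOc1cc(OCc2ccccc2)c(OCc2ccccc2)cc1OCC=C | intermediate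
8 | 2-allyl-6-(allyloxy)-3,4-bis(benzyloxy)phenol | C=CCOc1cc(OCc2ccccc2)c(OCc2ccccc2)c(CC=C)c1O | intermediate
9 | 3,6-diallyl-4,5-bis(benzyloxy)benzene-1,2-diol | C=CCc1c(O)c(O)c(CC=C)c(OCc2ccccc2)c1OCc1ccccc1 | intermediate
10 | 1,4-diallyl-2,3-bis(benzyloxy)-5,6-bis(methoxymethoxy)benzene | C=CCc1c(OCOC)c(OCOC)c(CC=C)c(OCc2ccccc2)c1OCc1ccccc1 | intermediate
11 | 3,3'-[2,3-bis(benzyloxy)-5,6-bis(methoxymethoxy)-1,4-phenylene]bis(propane-1,2-diol), diastereomer mixture | OCC(O)Cc1c(OCOC)c(OCOC)c(CC(O)CO)c(OCc2ccccc2)c1OCc1ccccc1 | intermediate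
12 | 2,2'-[2,3-bis(benzyloxy)-5,6-bis(methoxymethoxy)-1,4-phenylene]diacetaldehyde | O=CCc1c(OCOC)c(OCOC)c(CC=O)c(OCc2ccccc2)c1OCc1ccccc1 | intermediate
13 | methyl vinyl ketone | CC(=O)C=C | starting material
14 | 1,1'-{[2,3-bis(benzyloxy)-5,6-bis(methoxymethoxy)-1,4-phenylene]bis[(E)-ethene-2,1-diyl]}dipyrrolidine | COCOc1c(OCOC)c(/C=C/N2CCCC2)c(OCc2ccccc2)c(OCc2ccccc2)c1/C=C/N1CCCC1 | intermediate
15 | 2,2'-[2,3-bis(benzyloxy)-5,6-bis(methoxymethoxy)-1,4-phenylene]bis(5-oxohexanal), diastereomer mixture | CC(=O)CCC(C=O)c1c(OCOC)c(OCOC)c(C(C=O)CCC(C)=O)c(OCc2ccccc2)c1OCc1ccccc1 | intermediate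
16 | 4,4'-[2,3-bis(benzyloxy)-5,6-bis(methoxymethoxy)-1,4-phenylene]bis(cyclohex-2-en-1-one), dl/meso mixture | O=C1C=CC(CC1)c1c(OCOC)c(OCOC)c(C2C=CC(=O)CC2)c(OCc2ccccc2)c1OCc1ccccc1 | intermediate
17 | 2,3-bis(benzyloxy)-5,6-bis(methoxymethoxy)-1,4-bis[4-(trimethylsilyloxy)cyclohexa-2,4-dien-1-yl]benzene, dl/meso mixture | C[Si](C)(C)OC1=CCC(C=C1)c1c(OCOC)c(OCOC)c(C2CC=C(O[Si](C)(C)C)C=C2)c(OCc2ccccc2)c1OCc1ccccc1 | intermediate
18 | 4,4'-[2,3-bis(benzyloxy)-5,6-bis(methoxymethoxy)-1,4-phenylene]bis(cyclohexa-2,5-dien-1-one) | O=C1C=CC(C=C1)c1c(OCOC)c(OCOC)c(C2C=CC(=O)C=C2)c(OCc2ccccc2)c1OCc1ccccc1 | intermediate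
19 | 2',3'-bis(benzyloxy)-5',6'-bis(methoxymethoxy)-[1,1':4',1''-terphenyl]-4,4''-diol | COCOc1c(OCOC)c(-c2ccc(O)cc2)c(OCc2ccccc2)c(OCc2ccccc2)c1-c1ccc(O)cc1 | intermediate
20 | 2',3',4,4''-tetrakis(benzyloxy)-5',6'-bis(methoxymethoxy)-1,1':4',1''-terphenyl | COCOc1c(OCOC)c(-c2ccc(OCc3ccccc3)cc2)c(OCc2ccccc2)c(OCc2ccccc2)c1-c1ccc(OCc2ccccc2)cc1 | intermediate
21 | 4,4'',5',6'-tetrakis(benzyloxy)-[1,1':4',1''-terphenyl]-2',3'-diol | Oc1c(O)c(-c2ccc(OCc3ccccc3)cc2)c(OCc2ccccc2)c(OCc2ccccc2)c1-c1ccc(OCc2ccccc2)cc1 | intermediate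
22 | benzoyl chloride | O=C(Cl)c1ccccc1 | starting material
23 | 4,4'',5',6'-tetrakis(benzyloxy)-[1,1':4',1''-terphenyl]-2',3'-diyl dibenzoate | O=C(Oc1c(OC(=O)c2ccccc2)c(-c2ccc(OCc3ccccc3)cc2)c(OCc2ccccc2)c(OCc2ccccc2)c1-c1ccc(OCc2ccccc2)cc1)c1ccccc1 | intermediate
24 | 4,4'',5',6'-tetrahydroxy-[1,1':4',1''-terphenyl]-2',3'-diyl dibenzoate | O=C(Oc1c(OC(=O)c2ccccc2)c(-c2ccc(O)cc2)c(O)c(O)c1-c1ccc(O)cc1)c1ccccc1 | target

**Total step count:** 12. **Longest linear sequence:** 12 (from 1).

**Steps most likely to fail**

Step 7. The two ortho-alkoxy groups may slow C–C bond formation at the benzylic carbons, so one arm could lag behind the other. Aldehyde self-condensation, a second Michael addition or polymerisation of the acceptor could then take over.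
The fallback gives up de novo ring construction. It sets out from 5 and returns at 20, bypassing steps 3–9. Catechol 5 would be protected (NaH, MOMCl, DMF) as 1,2-bis(benzyloxy)-4,5-bis(methoxymethoxy)benzene F1. This would be brominated at its two remaining ring positions (NBS, 2.1 equiv, DMF, 0 °C → rt, dark) to 1,2-bis(benzyloxy)-3,6-dibromo-4,5-bis(methoxymethoxy)benzene F2. A double Suzuki–Miyaura coupling with commercial 4-(benzyloxy)phenylboronic acid (Pd(OAc)2/SPhos, K3PO4, toluene–H2O, 100 °C) would then give 20.

Step 8. Enolisation of both rings may be incomplete, the silyl dienol ethers may revert to enones by protodesilylation, or palladium may precipitate before both rings are oxidised, leaving the material half aromatised.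
The fallback replaces the metal-mediated dehydrogenation by a chalcogen elimination. It sets out from 16 and returns at 19. α'-Selenenylation (LiHMDS, then PhSeCl, THF, −78 °C) would give 4,4'-[2,3-bis(benzyloxy)-5,6-bis(methoxymethoxy)-1,4-phenylene]bis[6-(phenylselanyl)cyclohex-2-en-1-one] F3. Oxidation (H2O2, pyridine, CH2Cl2, 0 °C) would trigger selenoxide syn elimination, and the resulting dienones tautomerise to 19.

Step 2. Oxygen may be delivered in part to the more hindered ortho position, the quinone may lose a benzyloxy group by addition–elimination, or the catechol may reoxidise during work-up.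
The fallback installs the oxygen through a carbon handle. It sets out from 3 and returns at 5. Magnesium-mediated ortho-formylation (MgCl2, Et3N, paraformaldehyde, MeCN, reflux; Casnati–Skattebøl) at the less hindered ortho carbon would give 4,5-bis(benzyloxy)-2-hydroxybenzaldehyde F4. A Dakin oxidation (H2O2, aq. NaOH, THF, 0 °C → rt) would then convert it into 5.

**Further compounds**
F1 | step 7 | 1,2-bis(benzyloxy)-4,5-bis(methoxymethoxy)benzene | COCOc1cc(OCc2ccccc2)c(OCc2ccccc2)cc1OCOC
F2 | step 7 | 1,2-bis(benzyloxy)-3,6-dibromo-4,5-bis(methoxymethoxy)benzene | COCOc1c(OCOC)c(Br)c(OCc2ccccc2)c(OCc2ccccc2)c1Br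
F3 | step 8 | 4,4'-[2,3-bis(benzyloxy)-5,6-bis(methoxymethoxy)-1,4-phenylene]bis[6-(phenylselanyl)cyclohex-2-en-1-one], diastereomer mixture | O=C1C=CC(CC1[Se]c1ccccc1)c1c(OCOC)c(OCOC)c(C2C=CC(=O)C([Se]c3ccccc3)C2)c(OCc2ccccc2)c1OCc1ccccc1
F4 | step 2 | 4,5-bis(benzyloxy)-2-hydroxybenzaldehyde | O=Cc1cc(OCc2ccccc2)c(OCc2ccccc2)cc1O
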